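**Retrosynthetic overview**

1. Carbons are numbered C1–C24 in the order of the target SMILES (C22 = CMe2). The 1,2-dioxane is disconnected last, at O–C18 (intramolecular SN2 of a C14 hydroperoxide on a C18 mesylate); C18/C19 go back to an Evans syn-aldol and C14–OO to the anti-perhydrolysis of an epoxide built on C12 from (S)-2-methylglycidol.
2. Ring B is disconnected at C6–C8: C6 is the β-carbon of the ring A C2 enone, and C8 is the free terminus of the allylsilane C8=C9–C10H2–SiMe3 that hangs from C5 through C22 and C11.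
3. A TiCl4-promoted intramolecular Hosomi–Sakurai addition therefore closes ring B cis-fused and leaves C9=C10 as the methylene, with no C9 ketone ever placed next to C11.
4. The enone comes from anisole: Friedel–Crafts union with 3-methylbut-2-enoic acid (C5–C22), Birch reduction (ring A), Evans alkylation (C11), ester-to-allylsilane conversion (C9), chiral lithium amide desymmetrisation (C5).
5. Ring order: ring A (from the arene), ring B (key step), 1,2-dioxane (last).

Key step: step 13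

Remark: the facial sense of the lithium amide deprotonation is taken over from 4-tert-butylcyclohexanone, and the epoxide perhydrolysis is taken to be an anti (inverting) opening at the tertiary carbon.

Shorthand: Dec = (2R,4aS,8aS)-1,1-dimethyl-3,6-dimethylidenedecahydronaphthalen-2-yl (C22 = position 1, C11 = 2, C9 = 3, C6 = 4a, C2 = 6, C5 = 8a). The C11 side chain is carried through the key step as CH2OBn (C12 only), because C13–C16 arrive later as a chiral glycidyl unit.

**Route**

Step 1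
Reactants: 1 anisole; 2 3-methylbut-2-enoic acid
Product: 3 3-(4-methoxyphenyl)-3-methylbutanoic acid
Conditions: AlCl3 (2.5 equiv), CH2Cl2, 0 °C → rt; aq. HCl
Reagents that add atoms: none
Why: Friedel–Crafts alkylation by the tertiary cation of the AlCl3-activated acrylic acid goes para to the methoxy group and forms the C5–C22 bond with the quaternary CMe2 carbon.

Step 2
Reactants: 3 3-(4-methoxyphenyl)-3-methylbutanoic acid
Product: 5 3-methyl-3-(4-oxocyclohex-1-en-1-yl)butanoic acid, via dienol ether 4 (not isolated)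
Conditions: Li, NH3(l), THF, t-BuOH, −78 → −33 °C; NH4Cl; then (CO2H)2, MeOH/H2O, rt
Reagents that add atoms: water, O
Why: Birch reduction of the 4-alkylanisole (the carboxylate is inert) gives the 1-methoxycyclohexa-1,4-diene, and mild enol ether hydrolysis stops at the achiral β,γ-unsaturated ketone, so neither conjugation nor lactonisation onto an enone can occur.

Step 3
Reactants: 5 3-methyl-3-(4-oxocyclohex-1-en-1-yl)butanoic acid
Product: 6 3-methyl-3-(4-oxocyclohexyl)butanoic acid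
Conditions: H2 (3 atm), 10% Pd/C, EtOAc, rt
Reagents that add atoms: none
Why: heterogeneous hydrogenation of the ring alkene gives the 4-substituted cyclohexanone, whose two α-methylenes are left to be distinguished in step 11.

Step 4
Reactants: 6 3-methyl-3-(4-oxocyclohexyl)butanoic acid
Product: 7 3-(1,4-dioxaspiro[4.5]decan-8-yl)-3-methylbutanoic acid
Conditions: HOCH2CH2OH, TsOH (cat.), PhH, reflux (Dean–Stark); then LiOH, THF/H2O, rt (cleaves any hydroxyethyl ester); pH 5
Reagents that add atoms: ethane-1,2-diol, OCCO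
Why: dioxolane ketalisation masks the ring A ketone for the enolate and organocerium steps.

Step 5
Reactants: 7 3-(1,4-dioxaspiro[4.5]decan-8-yl)-3-methylbutanoic acid; 8 (4S)-4-benzyl-1,3-oxazolidin-2-one
Product: 10 (4S)-4-benzyl-3-[3-(1,4-dioxaspiro[4.5]decan-8-yl)-3-methylbutanoyl]-1,3-oxazolidin-2-one, via mixed pivalic anhydride 9 (not isolated)
Conditions: t-BuCOCl, Et3N, THF, −20 °C; then 8, LiCl, −20 °C → rt
Reagents that add atoms: none
Why: N-acylation of the oxazolidinone through the mixed anhydride, whose CH2-flanked carbonyl is the less hindered one, installs the auxiliary.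

Step 6
Reactants: 10 (4S)-4-benzyl-3-[3-(1,4-dioxaspiro[4.5]decan-8-yl)-3-methylbutanoyl]-1,3-oxazolidin-2-one
Product: 12 (4S)-4-benzyl-3-[(2R)-2-[(benzyloxy)methyl]-3-(1,4-dioxaspiro[4.5]decan-8-yl)-3-methylbutanoyl]-1,3-oxazolidin-2-one, via sodium (Z)-enolate 11 (not isolated)
Conditions: NaN(SiMe3)2, THF, −78 °C; BnOCH2Cl, −78 → −40 °C
Reagents that add atoms: benzyl chloromethyl ether, ClCOCc1ccccc1
Why: Evans alkylation, in which the chelated (Z)-enolate is attacked on the face away from the benzyl group of the (S)-auxiliary, sets C11 and brings in C12.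

Step 7
Reactants: 12 (4S)-4-benzyl-3-[(2R)-2-[(benzyloxy)methyl]-3-(1,4-dioxaspiro[4.5]decan-8-yl)-3-methylbutanoyl]-1,3-oxazolidin-2-one
Product: 14 (2R)-2-[(benzyloxy)methyl]-3-(1,4-dioxaspiro[4.5]decan-8-yl)-3-methylbutanoic acid, via peroxy acid 13 (not isolated)
Conditions: LiOH, H2O2, THF/H2O, 0 °C; Na2SO3; dilute HCl to pH 4, 0 °C
Reagents that add atoms: hydrogen peroxide (as LiOOH), OO
Why: the hydroperoxide anion attacks the exocyclic carbonyl selectively even in hindered imides and the peracid is reduced by sulfite, so C11 is not epimerised and 8 is recovered.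

Step 8
Reactants: 14 (2R)-2-[(benzyloxy)methyl]-3-(1,4-dioxaspiro[4.5]decan-8-yl)-3-methylbutanoic acid
Product: 15 methyl (2R)-2-[(benzyloxy)methyl]-3-(1,4-dioxaspiro[4.5]decan-8-yl)-3-methylbutanoate
Conditions: MeI, K2CO3, DMF, rt
Reagents that add atoms: iodomethane, CI
Why: SN2 O-alkylation of the carboxylate is insensitive to the hindrance around C9 and leaves C11 untouched.

Step 9
Reactants: 15 methyl (2R)-2-[(benzyloxy)methyl]-3-(1,4-dioxaspiro[4.5]decan-8-yl)-3-methylbutanoate; 16 (trimethylsilyl)methylmagnesium chloride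
Product: 18 8-[(3S)-4-(benzyloxy)-2-methyl-3-{3-(trimethylsilyl)prop-1-en-2-yl}butan-2-yl]-1,4-dioxaspiro[4.5]decane, via bis(silylmethyl)carbinol 17 (not isolated)
Conditions: CeCl3 (anhydrous), THF; 16 (5 equiv), −78 °C → rt; NH4Cl; then SiO2, CH2Cl2, rt
Reagents that add atoms: none
Why: double addition of the weakly basic organocerium reagent to the ester followed by Peterson elimination of one β-silyl group turns C9 into the 2-substituted allylsilane (C8=C9–C10–Si) without enolising C11 (the S descriptor in 18 is a CIP change only).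

Step 10
Reactants: 18 8-[(3S)-4-(benzyloxy)-2-methyl-3-{3-(trimethylsilyl)prop-1-en-2-yl}butan-2-yl]-1,4-dioxaspiro[4.5]decane
Product: 19 4-[(3S)-4-(benzyloxy)-2-methyl-3-{3-(trimethylsilyl)prop-1-en-2-yl}butan-2-yl]cyclohexan-1-one
Conditions: PPTS, acetone/H2O, 55 °C
Reagents that add atoms: water, O
Why: weak-acid ketal hydrolysis frees the ring A ketone, and the allylsilane, which needs a strong acid for protodesilylation, should survive.

Step 11
Reactants: 19 4-[(3S)-4-(benzyloxy)-2-methyl-3-{3-(trimethylsilyl)prop-1-en-2-yl}butan-2-yl]cyclohexan-1-one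
Product: 20 [(4S)-4-{(3S)-4-(benzyloxy)-2-methyl-3-[3-(trimethylsilyl)prop-1-en-2-yl]butan-2-yl}cyclohex-1-en-1-yl]oxy(trimethyl)silane
Conditions: (R,R)-[PhCH(CH3)]2NH, n-BuLi, LiCl, THF, −78 °C; Me3SiCl (internal quench), then 19, −100 → −78 °C
Reagents that add atoms: chlorotrimethylsilane, C[Si](C)(C)Cl
Why: desymmetrising deprotonation by the chiral lithium amide removes one of the two axial α-protons of the equatorially substituted chair and the enolate is silylated in situ, which sets C5 (S) by reagent control; the minor C5 epimer is a diastereomer to be removed by chromatography.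

Step 12
Reactants: 20 [(4S)-4-{(3S)-4-(benzyloxy)-2-methyl-3-[3-(trimethylsilyl)prop-1-en-2-yl]butan-2-yl}cyclohex-1-en-1-yl]oxy(trimethyl)silane
Product: 21 (4S)-4-{(3S)-4-(benzyloxy)-2-methyl-3-[3-(trimethylsilyl)prop-1-en-2-yl]butan-2-yl}cyclohex-2-en-1-one
Conditions: IBX, 4-methoxypyridine N-oxide, DMSO, rt
Reagents that add atoms: none
Why: IBX·N-oxide dehydrogenation of the silyl enol ether places the C6=C7 double bond on the side fixed in step 11 and, unlike a Pd(OAc)2 oxidation in which divalent palladium could also attack the 2-substituted allylsilane, should leave that group alone.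

Step 13
Reactants: 21 (4S)-4-{(3S)-4-(benzyloxy)-2-methyl-3-[3-(trimethylsilyl)prop-1-en-2-yl]butan-2-yl}cyclohex-2-en-1-one
Product: 23 (4aS,6R,8aR)-6-[(benzyloxy)methyl]-5,5-dimethyl-7-methylideneoctahydronaphthalen-2(1H)-one, via trichlorotitanium enolate 22 (not isolated)
Conditions: TiCl4 (1.2 equiv), CH2Cl2, −78 °C; aq. NaHCO3
Reagents that add atoms: none
Why: TiCl4 binds the C2 carbonyl, the allylsilane terminus C8 adds to the β-carbon C6, and the β-silyl cation at C9 loses Me3SiCl to leave the C9=C10 methylene and a titanium enolate that is protonated on work-up; this is an intramolecular Hosomi–Sakurai conjugate addition, with the Lewis-acid cyclisations of cyclohexenones carrying an allylsilane chain at C4 as the closest known reaction type. Ring B closes in the 6-exo-trig mode with respect to the C6=C7 bond. The only new stereocentre, C6, is set by the tether: with the bulky C5 substituent pseudo-equatorial, the three-atom chain C22–C11–C9 can deliver C8 only along the axial trajectory on the face syn to the C5–C22 bond, so the ring fusion is cis. The step needs 1,4- over 1,2-addition, which the chain length secures because 1,2-attack would give a bridged eight-membered ring, and it needs cis over trans fusion, which rests on the stereoelectronic preference for the chair enolate even though C12 must then sit axial on the forming ring. C5 and C11 are spectators and no C9 carbonyl is formed, so C11 cannot epimerise.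

Step 14
Reactants: 23 (4aS,6R,8aR)-6-[(benzyloxy)methyl]-5,5-dimethyl-7-methylideneoctahydronaphthalen-2(1H)-one
Product: 24 (2R,4aS,8aS)-2-[(benzyloxy)methyl]-1,1-dimethyl-3,6-dimethylidenedecahydronaphthalene
Conditions: Ph3PCH3Br, KOC(CH3)3, THF, 0 °C → rt
Reagents that add atoms: methyltriphenylphosphonium bromide (as its ylide), C[P+](c1ccccc1)(c1ccccc1)c1ccccc1.[Br-]
Why: Wittig methylenation of the unhindered C2 ketone, which has no stereocentre at either α-carbon.

Step 15
Reactants: 24 (2R,4aS,8aS)-2-[(benzyloxy)methyl]-1,1-dimethyl-3,6-dimethylidenedecahydronaphthalene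
Product: 25 (Dec)methanol
Conditions: Li, NH3(l), THF, −78 °C; NH4Cl
Reagents that add atoms: none
Why: dissolving-metal cleavage of the benzyl ether, under which isolated 1,1-disubstituted alkenes are not reduced.

Step 16
Reactants: 25 (Dec)methanol
Product: 26 (2R,4aS,8aS)-2-(iodomethyl)-1,1-dimethyl-3,6-dimethylidenedecahydronaphthalene
Conditions: I2, PPh3, imidazole, PhMe, 60 °C
Reagents that add atoms: iodine, II
Why: Appel-type iodination by SN2 attack of iodide on the alkoxyphosphonium salt at C12, which the β-branching only slows.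

Step 17
Reactants: 27 [(2S)-2-methyloxiran-2-yl]methanol
Product: 28 [(2R)-2-methyloxiran-2-yl]methyl 4-methylbenzenesulfonate
Conditions: TsCl, Et3N, DMAP (cat.), CH2Cl2, 0 °C
Reagents that add atoms: 4-methylbenzenesulfonyl chloride, Cc1ccc(cc1)S(=O)(=O)Cl
Why: O-sulfonylation of the primary alcohol leaves the quaternary stereocentre (the future C14) untouched, the change from S to R being a CIP change only.

Step 18
Reactants: 26 (2R,4aS,8aS)-2-(iodomethyl)-1,1-dimethyl-3,6-dimethylidenedecahydronaphthalene; 28 [(2R)-2-methyloxiran-2-yl]methyl 4-methylbenzenesulfonate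
Product: 31 (2R)-2-methyl-2-[2-(Dec)ethyl]oxirane, via alkylmagnesium iodide 29 (not isolated), via tosyloxy alcohol 30 (not isolated)
Conditions: Mg, Et2O, 35 °C; CuI (10 mol%), 28, THF, −40 → −10 °C; NH4Cl; then K2CO3, MeOH, rt
Reagents that add atoms: none
Why: copper-catalysed Grignard opening of the glycidyl sulfonate at its epoxide CH2 (C13) forms C12–C13, and the tertiary alkoxide then displaces the primary tosylate (3-exo-tet), so the C14–O bond and its configuration pass unchanged into the new 2,2-disubstituted epoxide.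

Step 19
Reactants: 31 (2R)-2-methyl-2-[2-(Dec)ethyl]oxirane
Product: 32 (2S)-2-hydroperoxy-2-methyl-4-(Dec)butan-1-ol
Conditions: H2O2 (anhydrous, in Et2O, 10 equiv), H3PMo12O40 (3 mol%), Et2O, rt
Reagents that add atoms: hydrogen peroxide, OO
Why: acid-catalysed perhydrolysis of a 2,2-disubstituted epoxide opens the tertiary C–O bond by anti attack of H2O2, which installs the C14 hydroperoxide with inversion (C14 now as in the target); being ionic, it does not engage the two exocyclic alkenes that would compete in any radical hydroperoxidation of an alkene.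

Step 20
Reactants: 32 (2S)-2-hydroperoxy-2-methyl-4-(Dec)butan-1-ol
Product: 33 triethyl{[(2S)-2-methyl-4-(Dec)-2-[(triethylsilyl)peroxy]butyl]oxy}silane
Conditions: Et3SiCl, imidazole, DMAP (cat.), DMF, 0 °C
Reagents that add atoms: chlorotriethylsilane, CC[Si](CC)(CC)Cl
Why: silylation of both the hydroperoxide and the primary hydroxyl, the triethylsilyl peroxide being the usual mask of a tertiary hydroperoxide.

Step 21
Reactants: 33 triethyl{[(2S)-2-methyl-4-(Dec)-2-[(triethylsilyl)peroxy]butyl]oxy}silane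
Product: 34 (2S)-2-methyl-4-(Dec)-2-[(triethylsilyl)peroxy]butanal
Conditions: (COCl)2, DMSO, CH2Cl2, −78 → −40 °C; Et3N, −78 → 0 °C
Reagents that add atoms: none
Why: Swern conditions oxidise a primary triethylsilyl ether directly to the aldehyde while the less basic silyl peroxide oxygen is not attacked, and the quaternary α-carbon rules out enolisation or elimination.

Step 22
Reactants: 34 (2S)-2-methyl-4-(Dec)-2-[(triethylsilyl)peroxy]butanal
Product: 35 (2E,4S)-N-methoxy-N,4-dimethyl-6-(Dec)-4-[(triethylsilyl)peroxy]hex-2-enamide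
Conditions: (EtO)2P(O)CH2C(O)N(OMe)Me, NaH, THF, 0 °C → rt
Reagents that add atoms: diethyl {2-[methoxy(methyl)amino]-2-oxoethyl}phosphonate, CCOP(=O)(CC(=O)N(C)OC)OCC
Why: Horner–Wadsworth–Emmons olefination gives the (E)-unsaturated Weinreb amide and adds C17 and C18 without the over-olefination that a formyl ylide would risk.

Step 23
Reactants: 35 (2E,4S)-N-methoxy-N,4-dimethyl-6-(Dec)-4-[(triethylsilyl)peroxy]hex-2-enamide
Product: 36 (2E,4S)-4-methyl-6-(Dec)-4-[(triethylsilyl)peroxy]hex-2-enal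
Conditions: i-Bu2AlH, THF, −78 °C; aq. potassium sodium tartrate
Reagents that add atoms: none
Why: the Weinreb amide is reduced through its stable aluminium chelate to the enal, and silyl peroxides tolerate i-Bu2AlH at low temperature.

Step 24
Reactants: 36 (2E,4S)-4-methyl-6-(Dec)-4-[(triethylsilyl)peroxy]hex-2-enal
Product: 37 (4S)-4-methyl-6-(Dec)-4-[(triethylsilyl)peroxy]hexanal
Conditions: Hantzsch ester, (PhCH2)2NH2+ CF3CO2− (10 mol%), THF, rt
Reagents that add atoms: none
Why: iminium-catalysed transfer hydrogenation (organocatalytic conjugate reduction of enals) saturates only the conjugated C16=C17 bond and is metal-free, so the two ring methylenes and the peroxide are not touched.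

Step 25
Reactants: 37 (4S)-4-methyl-6-(Dec)-4-[(triethylsilyl)peroxy]hexanal; 38 (4R)-4-benzyl-3-propanoyl-1,3-oxazolidin-2-one
Product: 40 (4R)-4-benzyl-3-{(2R,3S,6S)-3-hydroxy-2,6-dimethyl-8-(Dec)-6-[(triethylsilyl)peroxy]octanoyl}-1,3-oxazolidin-2-one, via dibutylboron (Z)-enolate 39 (not isolated)
Conditions: 38, Bu2BOTf, i-Pr2NEt, CH2Cl2, 0 °C; then 37, −78 → 0 °C; pH 7 buffer, MeOH, H2O2, 0 °C
Reagents that add atoms: none
Why: Evans syn-aldol, in which the (Z)-boron enolate of the (R)-auxiliary adds through the Zimmerman–Traxler chair, sets C19 (final configuration) and C18 (S, to be inverted in step 29) by reagent control.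

Step 26
Reactants: 40 (4R)-4-benzyl-3-{(2R,3S,6S)-3-hydroxy-2,6-dimethyl-8-(Dec)-6-[(triethylsilyl)peroxy]octanoyl}-1,3-oxazolidin-2-one
Product: 41 (2S,3S,6S)-2,6-dimethyl-8-(Dec)-6-[(triethylsilyl)peroxy]octane-1,3-diol
Conditions: LiBH4, MeOH (1 equiv), Et2O, 0 °C
Reagents that add atoms: none
Why: reductive removal of the auxiliary gives the 1,3-diol without base, so neither retro-aldol cleavage nor C19 epimerisation is expected (the S descriptor at C19 is a CIP change only).

Step 27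
Reactants: 41 (2S,3S,6S)-2,6-dimethyl-8-(Dec)-6-[(triethylsilyl)peroxy]octane-1,3-diol
Product: 42 (2S,3S,6S)-1-[(tert-butyldimethylsilyl)oxy]-2,6-dimethyl-8-(Dec)-6-[(triethylsilyl)peroxy]octan-3-ol
Conditions: t-BuMe2SiCl, imidazole, CH2Cl2, 0 °C
Reagents that add atoms: tert-butylchlorodimethylsilane, CC(C)(C)[Si](C)(C)Cl
Why: selective silylation of the primary hydroxyl leaves only the C18 hydroxyl free.

Step 28
Reactants: 42 (2S,3S,6S)-1-[(tert-butyldimethylsilyl)oxy]-2,6-dimethyl-8-(Dec)-6-[(triethylsilyl)peroxy]octan-3-ol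
Product: 43 (2S,3S,6S)-1-[(tert-butyldimethylsilyl)oxy]-2,6-dimethyl-8-(Dec)-6-[(triethylsilyl)peroxy]octan-3-yl methanesulfonate
Conditions: MsCl, Et3N, CH2Cl2, −20 °C
Reagents that add atoms: methanesulfonyl chloride, CS(=O)(=O)Cl
Why: sulfonylation turns the C18 hydroxyl into the leaving group, and with C21 at the alcohol oxidation level no E1cB elimination is possible.

Step 29
Reactants: 43 (2S,3S,6S)-1-[(tert-butyldimethylsilyl)oxy]-2,6-dimethyl-8-(Dec)-6-[(triethylsilyl)peroxy]octan-3-yl methanesulfonate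
Product: 46 (2S)-2-{(3R,6S)-6-methyl-6-[2-(Dec)ethyl]-1,2-dioxan-3-yl}propan-1-ol, via hydroperoxy mesylate 44 (not isolated), via dioxane silyl ether 45 (not isolated)
Conditions: Bu4NF, THF, 0 °C → rt
Reagents that add atoms: none
Why: fluoride frees the tertiary peroxide anion, which displaces the C18 mesylate in a 6-exo-tet SN2 reaction (intramolecular alkylation of a hydroperoxide) with inversion to the 3R centre, the chair transition state holding the C13 chain and the C19 branch equatorial, and the primary silyl ether is cleaved in the same pot.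

Step 30
Reactants: 46 (2S)-2-{(3R,6S)-6-methyl-6-[2-(Dec)ethyl]-1,2-dioxan-3-yl}propan-1-ol
Product: 48 (2R)-2-{(3R,6S)-6-methyl-6-[2-(Dec)ethyl]-1,2-dioxan-3-yl}propanoic acid, via aldehyde 47 (not isolated)
Conditions: TEMPO (20 mol%), PhI(OAc)2, MeCN/H2O, rt
Reagents that add atoms: water, O
Why: oxoammonium oxidation of the primary alcohol through the aldehyde hydrate to the acid runs near neutral pH, so the β-peroxy aldehyde should neither epimerise at C19 nor open by retro-Michael reaction, and the alkenes and the peroxide are spared.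

**Compound list**

1 | anisole | COc1ccccc1 | starting material
2 | 3-methylbut-2-enoic acid | CC(C)=CC(=O)O | starting material
3 | 3-(4-methoxyphenyl)-3-methylbutanoic acid | COc1ccc(cc1)C(C)(C)CC(=O)O | intermediate
4 | 3-(4-methoxycyclohexa-1,4-dien-1-yl)-3-methylbutanoic acid | COC1=CCC(=CC1)C(C)(C)CC(=O)O | intermediate (not isolated)
5 | 3-methyl-3-(4-oxocyclohex-1-en-1-yl)butanoic acid | O=C1CCC(=CC1)C(C)(C)CC(=O)O | intermediate
6 | 3-methyl-3-(4-oxocyclohexyl)butanoic acid | O=C1CCC(CC1)C(C)(C)CC(=O)O | intermediate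
7 | 3-(1,4-dioxaspiro[4.5]decan-8-yl)-3-methylbutanoic acid | OC(=O)CC(C)(C)C1CCC2(CC1)OCCO2 | intermediate
8 | (4S)-4-benzyl-1,3-oxazolidin-2-one | O=C1N[C@@H](Cc2ccccc2)CO1 | starting material
9 | mixed anhydride of 7 with pivalic acid | CC(C)(C)C(=O)OC(=O)CC(C)(C)C1CCC2(CC1)OCCO2 | intermediate (not isolated)
10 | (4S)-4-benzyl-3-[3-(1,4-dioxaspiro[4.5]decan-8-yl)-3-methylbutanoyl]-1,3-oxazolidin-2-one | O=C(CC(C)(C)C1CCC2(CC1)OCCO2)N1[C@@H](Cc2ccccc2)COC1=O | intermediate
11 | sodium (Z)-enolate of 10 | [Na+].[O-]/C(=C\C(C)(C)C1CCC2(CC1)OCCO2)N1[C@@H](Cc2ccccc2)COC1=O | intermediate (not isolated)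
12 | (4S)-4-benzyl-3-[(2R)-2-[(benzyloxy)methyl]-3-(1,4-dioxaspiro[4.5]decan-8-yl)-3-methylbutanoyl]-1,3-oxazolidin-2-one | O=C([C@@H](COCc1ccccc1)C(C)(C)C1CCC2(CC1)OCCO2)N1[C@@H](Cc2ccccc2)COC1=O | intermediate
13 | (2R)-2-[(benzyloxy)methyl]-3-(1,4-dioxaspiro[4.5]decan-8-yl)-3-methylbutaneperoxoic acid | OOC(=O)[C@@H](COCc1ccccc1)C(C)(C)C1CCC2(CC1)OCCO2 | intermediate (not isolated)
14 | (2R)-2-[(benzyloxy)methyl]-3-(1,4-dioxaspiro[4.5]decan-8-yl)-3-methylbutanoic acid | OC(=O)[C@@H](COCc1ccccc1)C(C)(C)C1CCC2(CC1)OCCO2 | intermediate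
15 | methyl (2R)-2-[(benzyloxy)methyl]-3-(1,4-dioxaspiro[4.5]decan-8-yl)-3-methylbutanoate | COC(=O)[C@@H](COCc1ccccc1)C(C)(C)C1CCC2(CC1)OCCO2 | intermediate
16 | (trimethylsilyl)methylmagnesium chloride | C[Si](C)(C)C[Mg]Cl | starting material
17 | 2-[(2R)-1-(benzyloxy)-3-(1,4-dioxaspiro[4.5]decan-8-yl)-3-methylbutan-2-yl]-1,3-bis(trimethylsilyl)propan-2-ol | C[Si](C)(C)CC(O)(C[Si](C)(C)C)[C@@H](COCc1ccccc1)C(C)(C)C1CCC2(CC1)OCCO2 | intermediate (not isolated)
18 | 8-[(3S)-4-(benzyloxy)-2-methyl-3-{3-(trimethylsilyl)prop-1-en-2-yl}butan-2-yl]-1,4-dioxaspiro[4.5]decane | C=C(C[Si](C)(C)C)[C@@H](COCc1ccccc1)C(C)(C)C1CCC2(CC1)OCCO2 | intermediate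
19 | 4-[(3S)-4-(benzyloxy)-2-methyl-3-{3-(trimethylsilyl)prop-1-en-2-yl}butan-2-yl]cyclohexan-1-one | C=C(C[Si](C)(C)C)[C@@H](COCc1ccccc1)C(C)(C)C1CCC(=O)CC1 | intermediate
20 | [(4S)-4-{(3S)-4-(benzyloxy)-2-methyl-3-[3-(trimethylsilyl)prop-1-en-2-yl]butan-2-yl}cyclohex-1-en-1-yl]oxy(trimethyl)silane | C[Si](C)(C)OC1=CC[C@H](CC1)C(C)(C)[C@H](COCc2ccccc2)C(=C)C[Si](C)(C)C | intermediate
21 | (4S)-4-{(3S)-4-(benzyloxy)-2-methyl-3-[3-(trimethylsilyl)prop-1-en-2-yl]butan-2-yl}cyclohex-2-en-1-one (key-step precursor) | O=C1CC[C@@H](C=C1)C(C)(C)[C@H](COCc2ccccc2)C(=C)C[Si](C)(C)C | intermediate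
22 | trichlorotitanium enolate of 23 (O on C2, double bond C2=C7) | Cl[Ti](Cl)(Cl)OC=1CC[C@H]2[C@@H](C=1)CC(=C)[C@@H](COCc3ccccc3)C2(C)C | intermediate (not isolated)
23 | (4aS,6R,8aR)-6-[(benzyloxy)methyl]-5,5-dimethyl-7-methylideneoctahydronaphthalen-2(1H)-one (key-step product, cis-fused) | O=C1CC[C@H]2[C@@H](C1)CC(=C)[C@@H](COCc3ccccc3)C2(C)C | intermediate
24 | (2R,4aS,8aS)-2-[(benzyloxy)methyl]-1,1-dimethyl-3,6-dimethylidenedecahydronaphthalene | C=C1CC[C@H]2[C@@H](C1)CC(=C)[C@@H](COCc3ccccc3)C2(C)C | intermediate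
25 | (Dec)methanol | C=C1CC[C@H]2[C@@H](C1)CC(=C)[C@@H](CO)C2(C)C | intermediate
26 | (2R,4aS,8aS)-2-(iodomethyl)-1,1-dimethyl-3,6-dimethylidenedecahydronaphthalene | C=C1CC[C@H]2[C@@H](C1)CC(=C)[C@@H](CI)C2(C)C | intermediate
27 | [(2S)-2-methyloxiran-2-yl]methanol | C1O[C@@]1(C)CO | starting material
28 | [(2R)-2-methyloxiran-2-yl]methyl 4-methylbenzenesulfonate | C1O[C@@]1(C)COS(=O)(=O)c1ccc(C)cc1 | intermediate
29 | [(Dec)methyl]magnesium iodide | C=C1CC[C@H]2[C@@H](C1)CC(=C)[C@@H](C[Mg]I)C2(C)C | intermediate (not isolated)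
30 | (2R)-2-hydroxy-2-methyl-4-(Dec)butyl 4-methylbenzenesulfonate | C=C1CC[C@H]2[C@@H](C1)CC(=C)[C@@H](CC[C@](O)(C)COS(=O)(=O)c3ccc(C)cc3)C2(C)C | intermediate (not isolated)
31 | (2R)-2-methyl-2-[2-(Dec)ethyl]oxirane | C=C1CC[C@H]2[C@@H](C1)CC(=C)[C@@H](CC[C@]3(C)CO3)C2(C)C | intermediate
32 | (2S)-2-hydroperoxy-2-methyl-4-(Dec)butan-1-ol | C=C1CC[C@H]2[C@@H](C1)CC(=C)[C@@H](CC[C@@](OO)(C)CO)C2(C)C | intermediate
33 | triethyl{[(2S)-2-methyl-4-(Dec)-2-[(triethylsilyl)peroxy]butyl]oxy}silane | C=C1CC[C@H]2[C@@H](C1)CC(=C)[C@@H](CC[C@@](OO[Si](CC)(CC)CC)(C)CO[Si](CC)(CC)CC)C2(C)C | intermediate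
34 | (2S)-2-methyl-4-(Dec)-2-[(triethylsilyl)peroxy]butanal | C=C1CC[C@H]2[C@@H](C1)CC(=C)[C@@H](CC[C@@](OO[Si](CC)(CC)CC)(C)C=O)C2(C)C | intermediate
35 | (2E,4S)-N-methoxy-N,4-dimethyl-6-(Dec)-4-[(triethylsilyl)peroxy]hex-2-enamide | C=C1CC[C@H]2[C@@H](C1)CC(=C)[C@@H](CC[C@@](OO[Si](CC)(CC)CC)(C)/C=C/C(=O)N(C)OC)C2(C)C | intermediate
36 | (2E,4S)-4-methyl-6-(Dec)-4-[(triethylsilyl)peroxy]hex-2-enal | C=C1CC[C@H]2[C@@H](C1)CC(=C)[C@@H](CC[C@@](OO[Si](CC)(CC)CC)(C)/C=C/C=O)C2(C)C | intermediate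
37 | (4S)-4-methyl-6-(Dec)-4-[(triethylsilyl)peroxy]hexanal | C=C1CC[C@H]2[C@@H](C1)CC(=C)[C@@H](CC[C@@](OO[Si](CC)(CC)CC)(C)CCC=O)C2(C)C | intermediate
38 | (4R)-4-benzyl-3-propanoyl-1,3-oxazolidin-2-one | CCC(=O)N1[C@H](Cc2ccccc2)COC1=O | starting material
39 | dibutylboron (Z)-enolate of 38 | C/C=C(\OB(CCCC)CCCC)N1[C@H](Cc2ccccc2)COC1=O | intermediate (not isolated)
40 | (4R)-4-benzyl-3-{(2R,3S,6S)-3-hydroxy-2,6-dimethyl-8-(Dec)-6-[(triethylsilyl)peroxy]octanoyl}-1,3-oxazolidin-2-one | C=C1CC[C@H]2[C@@H](C1)CC(=C)[C@@H](CC[C@@](OO[Si](CC)(CC)CC)(C)CC[C@H](O)[C@@H](C)C(=O)N1[C@H](Cc3ccccc3)COC1=O)C2(C)C | intermediate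
41 | (2S,3S,6S)-2,6-dimethyl-8-(Dec)-6-[(triethylsilyl)peroxy]octane-1,3-diol | C=C1CC[C@H]2[C@@H](C1)CC(=C)[C@@H](CC[C@@](OO[Si](CC)(CC)CC)(C)CC[C@H](O)[C@@H](C)CO)C2(C)C | intermediate
42 | (2S,3S,6S)-1-[(tert-butyldimethylsilyl)oxy]-2,6-dimethyl-8-(Dec)-6-[(triethylsilyl)peroxy]octan-3-ol | C=C1CC[C@H]2[C@@H](C1)CC(=C)[C@@H](CC[C@@](OO[Si](CC)(CC)CC)(C)CC[C@H](O)[C@@H](C)CO[Si](C)(C)C(C)(C)C)C2(C)C | intermediate
43 | (2S,3S,6S)-1-[(tert-butyldimethylsilyl)oxy]-2,6-dimethyl-8-(Dec)-6-[(triethylsilyl)peroxy]octan-3-yl methanesulfonate | C=C1CC[C@H]2[C@@H](C1)CC(=C)[C@@H](CC[C@@](OO[Si](CC)(CC)CC)(C)CC[C@H](OS(C)(=O)=O)[C@@H](C)CO[Si](C)(C)C(C)(C)C)C2(C)C | intermediate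
44 | (2S,3S,6S)-1-[(tert-butyldimethylsilyl)oxy]-6-hydroperoxy-2,6-dimethyl-8-(Dec)octan-3-yl methanesulfonate | C=C1CC[C@H]2[C@@H](C1)CC(=C)[C@@H](CC[C@@](OO)(C)CC[C@H](OS(C)(=O)=O)[C@@H](C)CO[Si](C)(C)C(C)(C)C)C2(C)C | intermediate (not isolated)
45 | tert-butyl{(2S)-2-[(3R,6S)-6-methyl-6-[2-(Dec)ethyl]-1,2-dioxan-3-yl]propoxy}dimethylsilane | C=C1CC[C@H]2[C@@H](C1)CC(=C)[C@@H](CC[C@@]1(C)CC[C@H]([C@@H](C)CO[Si](C)(C)C(C)(C)C)OO1)C2(C)C | intermediate (not isolated)
46 | (2S)-2-{(3R,6S)-6-methyl-6-[2-(Dec)ethyl]-1,2-dioxan-3-yl}propan-1-ol | C=C1CC[C@H]2[C@@H](C1)CC(=C)[C@@H](CC[C@@]1(C)CC[C@H]([C@@H](C)CO)OO1)C2(C)C | intermediate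
47 | (2R)-2-{(3R,6S)-6-methyl-6-[2-(Dec)ethyl]-1,2-dioxan-3-yl}propanal | C=C1CC[C@H]2[C@@H](C1)CC(=C)[C@@H](CC[C@@]1(C)CC[C@H]([C@@H](C)C=O)OO1)C2(C)C | intermediate (not isolated)
48 | (2R)-2-{(3R,6S)-6-methyl-6-[2-((2R,4aS,8aS)-1,1-dimethyl-3,6-dimethylidenedecahydronaphthalen-2-yl)ethyl]-1,2-dioxan-3-yl}propanoic acid | C=C1CC[C@H]2[C@@H](C1)CC(=C)[C@@H](CC[C@@]1(C)CC[C@H]([C@@H](C)C(=O)O)OO1)C2(C)C | target

**Step count and risks**

Total step count: 30. Longest linear sequence: 29 steps (steps 1–16 and 18–30; step 17 prepares the glycidyl tosylate).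

Most likely to fail:

Step 13. Process: the chair transition state of the axial attack puts C12 and C4 in a 1,3-diaxial relation on the forming ring, so closure through the twisted (equatorial-attack) mode to the trans-fused decalone, or plain protodesilylation, may compete. Fallback, from 21 back to 23: bromodesilylation of 21 with N-bromosuccinimide (CH2Cl2, −78 °C; attack at C8 with loss of silicon) should give the allylic bromide (4S)-4-{(3S)-4-(benzyloxy)-3-(3-bromoprop-1-en-2-yl)-2-methylbutan-2-yl}cyclohex-2-en-1-one F1. Slow addition of Bu3SnH and AIBN in benzene at 80 °C then generates the 2-substituted allyl radical. Its 6-exo addition to C6 has an early transition state with little diaxial strain and is expected to close cis; hydrogen transfer to the α-keto radical returns the route at 23.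

Step 19. Process: capture of the ionising tertiary C14–O bond by the C9=C10 alkene (a six-membered cation–olefin closure), oxidation of the exocyclic alkenes by peroxomolybdate, or partial loss of configuration at C14. Fallback, from 31 back to 37: ring expansion of 31 with dimethylsulfoxonium methylide (Me3S(O)I, KOC(CH3)3, t-BuOH, 50 °C; attack at C16, then 4-exo-tet closure with the C14–O bond intact) should give the oxetane (2R)-2-methyl-2-[2-(Dec)ethyl]oxetane F2. Opening with H2O2 and Me3SiOTf in Et2O at −78 → 0 °C, a metal-free low-temperature perhydrolysis that inverts tertiary oxetane carbons, gives the γ-hydroperoxy alcohol (3S)-3-hydroperoxy-3-methyl-5-(Dec)pentan-1-ol F3. Silylation (Et3SiCl, imidazole) gives the bis(triethylsilyl) derivative triethyl{[(3S)-3-methyl-5-(Dec)-3-[(triethylsilyl)peroxy]pentyl]oxy}silane F4, and Swern oxidation gives the aldehyde (3S)-3-methyl-5-(Dec)-3-[(triethylsilyl)peroxy]pentanal F5, which is kept cold because a β-peroxy aldehyde can eliminate. Wittig reaction with Ph3P=CHOCH3 gives the enol ether triethyl{[(3S)-6-methoxy-3-methyl-1-(Dec)hex-5-en-3-yl]peroxy}silane F6, and hydrolysis with oxalic acid in wet THF returns the route at 37; the one-carbon homologation here replaces steps 22–24.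

Step 29. Process: elimination of the secondary mesylate, or its displacement by fluoride, before the hindered tertiary peroxide anion attacks C18. Fallback, from 37 to 48: the ring is closed by conjugate addition instead of substitution. Wittig reaction of 37 with Ph3P=C(CH3)CO2CH3 (CH2Cl2, rt) should give the enoate methyl (2E,6R)-2,6-dimethyl-8-(Dec)-6-[(triethylsilyl)peroxy]oct-2-enoate F7 (6R by CIP, same spatial arrangement at C14). Bu4NF in THF frees the peroxide anion, which adds 6-exo-trig to C18 (oxa-Michael addition) to give the ester methyl (2R)-2-{(3R,6S)-6-methyl-6-[2-(Dec)ethyl]-1,2-dioxan-3-yl}propanoate F8. The chair transition state should favour the 3,6-trans ring, but C19 arises by protonation, so the C18/C19 isomers would have to be separated. LiOH in aqueous THF then returns the route at 48.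

**Further compounds**

F1 | step 13 | (4S)-4-{(3S)-4-(benzyloxy)-3-(3-bromoprop-1-en-2-yl)-2-methylbutan-2-yl}cyclohex-2-en-1-one | O=C1CC[C@@H](C=C1)C(C)(C)[C@H](COCc2ccccc2)C(=C)CBr
F2 | step 19 | (2R)-2-methyl-2-[2-(Dec)ethyl]oxetane | C=C1CC[C@H]2[C@@H](C1)CC(=C)[C@@H](CC[C@]3(C)CCO3)C2(C)C
F3 | step 19 | (3S)-3-hydroperoxy-3-methyl-5-(Dec)pentan-1-ol | C=C1CC[C@H]2[C@@H](C1)CC(=C)[C@@H](CC[C@@](OO)(C)CCO)C2(C)C
F4 | step 19 | triethyl{[(3S)-3-methyl-5-(Dec)-3-[(triethylsilyl)peroxy]pentyl]oxy}silane | C=C1CC[C@H]2[C@@H](C1)CC(=C)[C@@H](CC[C@@](OO[Si](CC)(CC)CC)(C)CCO[Si](CC)(CC)CC)C2(C)C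
F5 | step 19 | (3S)-3-methyl-5-(Dec)-3-[(triethylsilyl)peroxy]pentanal | C=C1CC[C@H]2[C@@H](C1)CC(=C)[C@@H](CC[C@@](OO[Si](CC)(CC)CC)(C)CC=O)C2(C)C
F6 | step 19 | triethyl{[(3S)-6-methoxy-3-methyl-1-(Dec)hex-5-en-3-yl]peroxy}silane (E/Z mixture) | C=C1CC[C@H]2[C@@H](C1)CC(=C)[C@@H](CC[C@@](OO[Si](CC)(CC)CC)(C)CC=COC)C2(C)C
F7 | step 29 | methyl (2E,6R)-2,6-dimethyl-8-(Dec)-6-[(triethylsilyl)peroxy]oct-2-enoate | C=C1CC[C@H]2[C@@H](C1)CC(=C)[C@@H](CC[C@@](OO[Si](CC)(CC)CC)(C)CC/C=C(\C)C(=O)OC)C2(C)C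
F8 | step 29 | methyl (2R)-2-{(3R,6S)-6-methyl-6-[2-(Dec)ethyl]-1,2-dioxan-3-yl}propanoate | C=C1CC[C@H]2[C@@H](C1)CC(=C)[C@@H](CC[C@@]1(C)CC[C@H]([C@@H](C)C(=O)OC)OO1)C2(C)C
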